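**Retrosynthetic overview**
1. 19 ⇐ 16: only the C11=C12 double bond is added last (silyl enol ether dehydrogenation); every stereocentre is already present in 16.
2. 16 ⇐ 9 + 15: one radical chain reaction forms C6–C7 (lactone radical adds to the enone), C8–C14 (6-endo, ring C) and C13–C16 (5-exo-dig, ring D), so both carbocycles of the bicyclo[3.2.1]octane close in one operation.
3. 9 ⇐ 8 ⇐ 7 ⇐ 4: ring A with C4, C5 and C10 comes from the endo Diels–Alder reaction of citraconic anhydride 3 with silyl dienol ether 2; resolution as a menthyl hemiester, then reduction closes the lactone ring.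
4. 15 ⇐ 14 ⇐ 12 + 13: Morita–Baylis–Hillman reaction and lipase resolution fix C15.
5. Ring order: ring A (step 2), lactone ring (step 5), rings C and D together (step 10).

Assumption: atom labels C1–C20 follow the ent-kaurane skeleton (ring A = C1–C5 and C10, lactone C19(=O)–O–C6, C7 = linking CH2, bicyclo[3.2.1]octane = C8, C9, C11–C16, C17 = exocyclic CH2); racemic 4 and 5 are drawn as the enantiomer that is carried on after step 4.

**Step 1**
Reactants: 1 (E)-pent-3-en-2-one
Product: 2 (Z)-trimethyl(penta-2,4-dien-2-yloxy)silane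
Conditions: Me3SiCl, Et3N, DMF, 70 °C
Reagents that add atoms: chlorotrimethylsilane, C[Si](C)(C)Cl
Why: Thermodynamic silyl dienol ether formation (vinylogous enolisation through the linear dienolate); the Z enol ether, with oxygen cis to the vinyl group, is the more stable geometry and the one that reacts in step 2.

**Step 2**
Reactants: 2 (Z)-trimethyl(penta-2,4-dien-2-yloxy)silane; 3 citraconic anhydride (3-methylfuran-2,5-dione)
Product: 4 rac-(3aR,7R,7aR)-3a,7-dimethyl-7-(trimethylsilyloxy)-3a,4,7,7a-tetrahydro-2-benzofuran-1,3-dione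
Conditions: toluene, 60 °C, 48 h
Reagents that add atoms: none
Why: Thermal Diels–Alder reaction in which the fully substituted diene terminus (C10) bonds to the unsubstituted anhydride carbon (C5) for steric reasons and the endo transition state of the Z-diene (silyloxy inside) places the C10 methyl cis and the C10 oxygen trans to the anhydride, so C4, C5 and C10 are set together in the relative configuration of the target (racemic).

**Step 3**
Reactants: 4 rac-(3aR,7R,7aR)-3a,7-dimethyl-7-(trimethylsilyloxy)-3a,4,7,7a-tetrahydro-2-benzofuran-1,3-dione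
Product: 5 rac-(3aR,7R,7aR)-3a,7-dimethyl-7-(trimethylsilyloxy)hexahydro-2-benzofuran-1,3-dione
Conditions: H2 (1 atm), Pd/C, EtOAc, 23 °C
Reagents that add atoms: none
Why: Heterogeneous hydrogenation of the cis-disubstituted ring alkene; no stereocentre is formed or touched.

**Step 4**
Reactants: 5 rac-(3aR,7R,7aR)-3a,7-dimethyl-7-(trimethylsilyloxy)hexahydro-2-benzofuran-1,3-dione
Product: 7 (1R,2R,3R)-3-hydroxy-1,3-dimethyl-2-{[(1R,2S,5R)-5-methyl-2-(propan-2-yl)cyclohexyl]oxycarbonyl}cyclohexane-1-carboxylic acid, via silylated hemiester 6 (not isolated)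
Conditions: (−)-menthol, n-BuLi, THF, −78 °C; then 1 M HCl, THF, 23 °C; crystallisation
Reagents that add atoms: (1R,2S,5R)-(−)-menthol, CC(C)[C@@H]1CC[C@@H](C)C[C@H]1O
Why: Regioselective alcoholysis of the anhydride at the less hindered carbonyl (C6, on the CH carbon) gives two diastereomeric menthyl hemiesters from the two enantiomers of 5, which are separated by crystallisation (classical resolution), and the acid work-up cleaves the tertiary silyl ether without changing any stereocentre of the carried enantiomer.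

**Step 5**
Reactants: 7 (1R,2R,3R)-3-hydroxy-1,3-dimethyl-2-{[(1R,2S,5R)-5-methyl-2-(propan-2-yl)cyclohexyl]oxycarbonyl}cyclohexane-1-carboxylic acid
Product: 8 (3aR,4R,7aR)-3,4-dihydroxy-4,7a-dimethylhexahydro-2-benzofuran-1(3H)-one (lactol epimers at C3)
Conditions: (i-Bu)2AlH (3.3 equiv), CH2Cl2, −78 °C; aq. KNaC4H4O6
Reagents that add atoms: none
Why: Half-reduction of the ester to the aldehyde by (i-Bu)2AlH while the aluminium carboxylate stays inert, after which the cis aldehyde–acid closes to the hydroxylactone (lactone ring); C4, C5 and C10 are untouched and the lactol carbon (C6) is epimeric.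

**Step 6**
Reactants: 8 (3aR,4R,7aR)-3,4-dihydroxy-4,7a-dimethylhexahydro-2-benzofuran-1(3H)-one
Product: 9 (3aR,4R,7aR)-4-hydroxy-4,7a-dimethyl-3-(phenylselanyl)hexahydro-2-benzofuran-1(3H)-one (epimers at C3)
Conditions: N-(phenylselanyl)phthalimide, Bu3P, THF, −20 → 23 °C
Reagents that add atoms: N-(phenylselanyl)phthalimide, O=C1N([Se]c2ccccc2)C(=O)c2ccccc12
Why: Hemiacetal-selective selenation (alkoxyphosphonium formation, then substitution by benzeneselenolate) turns the lactol into a radical precursor; the tertiary alcohol does not react and the C6 configuration is irrelevant because this carbon becomes a radical.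

**Step 7**
Reactants: 10 N-methoxy-N-methylprop-2-enamide; 11 but-3-en-1-ylmagnesium bromide (CH2=CHCH2CH2MgBr)
Product: 12 hepta-1,6-dien-3-one
Conditions: THF, −78 → 0 °C; then cold 1 M HCl
Reagents that add atoms: none
Why: Weinreb ketone synthesis, in which the chelated tetrahedral magnesium adduct prevents over-addition and the cold acidic quench keeps the released amine from adding to the vinyl ketone.

**Step 8**
Reactants: 12 hepta-1,6-dien-3-one; 13 prop-2-ynal
Product: 14 rac-3-hydroxy-4-methylidenenon-8-en-1-yn-5-one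
Conditions: DABCO (30 mol%), THF, 0 °C
Reagents that add atoms: none
Why: Morita–Baylis–Hillman reaction, in which the amine-derived zwitterionic enolate of the vinyl ketone adds to the very electrophilic ynal and then eliminates the amine; the new carbinol centre (C15) is racemic.

**Step 9**
Reactants: 14 rac-3-hydroxy-4-methylidenenon-8-en-1-yn-5-one
Product: 15 (3R)-4-methylidene-5-oxonon-8-en-1-yn-3-yl acetate
Conditions: Amano lipase PS, vinyl acetate, t-BuOMe, 30 °C, to ca. 50% conversion
Reagents that add atoms: vinyl acetate, CC(=O)OC=C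
Why: Lipase-catalysed kinetic resolution by transesterification (Kazlauskas rule: the enantiomer with the large enone group and the small ethynyl group, here R, is acylated), which gives the R acetate directly and leaves the S alcohol to be removed by chromatography.

**Step 10**
Reactants: 9 (3aR,4R,7aR)-4-hydroxy-4,7a-dimethyl-3-(phenylselanyl)hexahydro-2-benzofuran-1(3H)-one; 15 (3R)-4-methylidene-5-oxonon-8-en-1-yn-3-yl acetate
Product: 16 (1R,5R,7R)-1-{[(1R,3aR,7R,7aS)-7-hydroxy-3a,7-dimethyl-3-oxooctahydro-2-benzofuran-1-yl]methyl}-6-methylidene-2-oxobicyclo[3.2.1]octan-7-yl acetate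
Conditions: (Me3Si)3SiH (syringe pump, 8 h), AIBN, PhH, 80 °C, 15 (3 equiv), 0.02 M
Reagents that add atoms: none
Why: Proposed new method: the silyl radical abstracts PhSe from 9 to give the nucleophilic C6 α-acyloxy radical, which adds on the convex face (anti to ring A, setting C6) to the CH2 terminus of enone 15 (Giese addition, as for anomeric radicals); the resulting tertiary α-keto radical cyclises 6-endo onto the butenyl chain, anti to the ethynyl group with the propargylic C–H eclipsing the acyl group (acyclic 1,2-induction of the Guindon type, setting C8 relative to C15), and the secondary radical then closes 5-exo-dig onto the alkyne (ring D, C13 fixed by the bridge) before the vinyl radical takes hydrogen from the silane; the closest known reaction type is the tandem 6-endo/5-exo radical cyclisation of α-keto radicals to bicyclo[3.2.1]octanes (Mn(OAc)3 or tin hydride mediated).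

**Step 11**
Reactants: 16 (1R,5R,7R)-1-{[(1R,3aR,7R,7aS)-7-hydroxy-3a,7-dimethyl-3-oxooctahydro-2-benzofuran-1-yl]methyl}-6-methylidene-2-oxobicyclo[3.2.1]octan-7-yl acetate
Product: 19 (1R,5S,7R)-1-{[(1R,3aR,7R,7aS)-7-hydroxy-3a,7-dimethyl-3-oxooctahydro-2-benzofuran-1-yl]methyl}-6-methylidene-2-oxobicyclo[3.2.1]oct-3-en-7-yl acetate (CNP0172716.1), via bis-silyl enol ether 17 (not isolated), via 10-O-silyl enone 18 (not isolated)
Conditions: Me3SiOTf, Et3N, CH2Cl2, 0 °C; then 2-iodoxybenzoic acid·4-methoxypyridine N-oxide, DMSO, 23 °C; then 1 M HCl, THF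
Reagents that add atoms: none
Why: Soft enolisation gives the only possible silyl enol ether (C8 is quaternary) and silylates the tertiary alcohol, the 2-iodoxybenzoic acid complex dehydrogenates the silyl enol ether to the enone (Nicolaou variant of the Saegusa oxidation), and dilute acid removes the tertiary silyl ether without touching any stereocentre.

**Compound list**
1 | (E)-pent-3-en-2-one | C/C=C/C(C)=O | starting material
2 | (Z)-trimethyl(penta-2,4-dien-2-yloxy)silane | C=C/C=C(/C)O[Si](C)(C)C | intermediate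
3 | citraconic anhydride (3-methylfuran-2,5-dione) | CC1=CC(=O)OC1=O | starting material
4 | rac-(3aR,7R,7aR)-3a,7-dimethyl-7-(trimethylsilyloxy)-3a,4,7,7a-tetrahydro-2-benzofuran-1,3-dione | O=C1OC(=O)[C@]2(C)CC=C[C@@](C)(O[Si](C)(C)C)[C@H]12 | intermediate
5 | rac-(3aR,7R,7aR)-3a,7-dimethyl-7-(trimethylsilyloxy)hexahydro-2-benzofuran-1,3-dione | O=C1OC(=O)[C@]2(C)CCC[C@@](C)(O[Si](C)(C)C)[C@H]12 | intermediate
6 | (1R,2R,3R)-1,3-dimethyl-2-{[(1R,2S,5R)-5-methyl-2-(propan-2-yl)cyclohexyl]oxycarbonyl}-3-(trimethylsilyloxy)cyclohexane-1-carboxylic acid (lithium salt in the flask) | OC(=O)[C@]1(C)CCC[C@@](C)(O[Si](C)(C)C)[C@@H]1C(=O)O[C@@H]1C[C@H](C)CC[C@H]1C(C)C | intermediate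
7 | (1R,2R,3R)-3-hydroxy-1,3-dimethyl-2-{[(1R,2S,5R)-5-methyl-2-(propan-2-yl)cyclohexyl]oxycarbonyl}cyclohexane-1-carboxylic acid | OC(=O)[C@]1(C)CCC[C@@](C)(O)[C@@H]1C(=O)O[C@@H]1C[C@H](C)CC[C@H]1C(C)C | intermediate
8 | (3aR,4R,7aR)-3,4-dihydroxy-4,7a-dimethylhexahydro-2-benzofuran-1(3H)-one (C3 epimers) | OC1OC(=O)[C@]2(C)CCC[C@@](C)(O)[C@H]12 | intermediate
9 | (3aR,4R,7aR)-4-hydroxy-4,7a-dimethyl-3-(phenylselanyl)hexahydro-2-benzofuran-1(3H)-one (C3 epimers) | c1ccccc1[Se]C1OC(=O)[C@]2(C)CCC[C@@](C)(O)[C@H]12 | intermediate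
10 | N-methoxy-N-methylprop-2-enamide | C=CC(=O)N(C)OC | starting material
11 | but-3-en-1-ylmagnesium bromide | C=CCC[Mg]Br | starting material
12 | hepta-1,6-dien-3-one | C=CC(=O)CCC=C | intermediate
13 | prop-2-ynal | C#CC=O | starting material
14 | rac-3-hydroxy-4-methylidenenon-8-en-1-yn-5-one | C#CC(O)C(=C)C(=O)CCC=C | intermediate
15 | (3R)-4-methylidene-5-oxonon-8-en-1-yn-3-yl acetate | C#C[C@@H](OC(C)=O)C(=C)C(=O)CCC=C | intermediate
16 | (1R,5R,7R)-1-{[(1R,3aR,7R,7aS)-7-hydroxy-3a,7-dimethyl-3-oxooctahydro-2-benzofuran-1-yl]methyl}-6-methylidene-2-oxobicyclo[3.2.1]octan-7-yl acetate | C=C1[C@@H]2CCC(=O)[C@@](C[C@H]3OC(=O)[C@]4(C)CCC[C@@](C)(O)[C@H]34)(C2)[C@@H]1OC(C)=O | intermediate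
17 | C9 trimethylsilyl enol ether (C9=C11) and C10 trimethylsilyl ether of 16 | C=C1[C@@H]2CC=C(O[Si](C)(C)C)[C@@](C[C@H]3OC(=O)[C@]4(C)CCC[C@@](C)(O[Si](C)(C)C)[C@H]34)(C2)[C@@H]1OC(C)=O | intermediate
18 | C10 trimethylsilyl ether of 19 | C=C1[C@@H]2C=CC(=O)[C@@](C[C@H]3OC(=O)[C@]4(C)CCC[C@@](C)(O[Si](C)(C)C)[C@H]34)(C2)[C@@H]1OC(C)=O | intermediate
19 | (1R,5S,7R)-1-{[(1R,3aR,7R,7aS)-7-hydroxy-3a,7-dimethyl-3-oxooctahydro-2-benzofuran-1-yl]methyl}-6-methylidene-2-oxobicyclo[3.2.1]oct-3-en-7-yl acetate (CNP0172716.1) | C=C1[C@@H]2C=CC(=O)[C@@](C[C@H]3OC(=O)[C@]4(C)CCC[C@@](C)(O)[C@H]34)(C2)[C@@H]1OC(C)=O | target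

**Step count**
Total steps: 11. Longest linear sequence: 8 steps (steps 1–6, 10 and 11); steps 7–9 are a three-step branch.

**Steps most likely to fail, with fallbacks**

Step 10 (radical cascade) is the main risk. The acyclic 1,2-induction that sets C8 rests on a small steric difference between ethynyl and acetoxy, some 5-exo closure of the α-keto radical is possible, and the silane can reduce radicals before they cyclise. The fallback builds the bicycle by polar, stepwise chemistry. It sets out from 9: Giese addition of the same C6 radical to methyl vinyl ketone ((Me3Si)3SiH, AIBN) gives 4-[(1R,3aR,7R,7aS)-7-hydroxy-3a,7-dimethyl-3-oxooctahydro-2-benzofuran-1-yl]butan-2-one F1. Mannich-type α-methylenation on the more substituted side (paraformaldehyde, N-methylanilinium trifluoroacetate, THF, reflux) gives the 3-methylidene ketone F2. Enamine Michael addition of succinaldehyde under (R)-α,α-diphenylprolinol trimethylsilyl ether catalysis, followed in the same flask by aldol condensation, gives the (1R)-4-oxocyclohex-2-en-1-yl acetaldehyde F3, with C13 set by the catalyst. Aldehyde α-methylenation (aqueous formaldehyde, pyrrolidine, propanoic acid) gives the prop-2-enal F4. LiN(SiMe3)2 at −78 °C forms the cross-conjugated enolate at C8, which adds to the enal carbonyl through a lithium-chelated transition state to give the 7-hydroxy bicyclic enone F5 (ring D; C8 fixed by the bridge, endo C15–OH). Acetylation (Ac2O, pyridine) comes back to the route at 19.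

Step 2 (Diels–Alder reaction) may be slow or poorly regioselective because one diene terminus is fully substituted, and the diene is hydrolytically labile. The fallback introduces the C10 oxygen after the cycloaddition. It sets out from 3: Diels–Alder reaction with (E)-penta-1,3-diene gives the endo adduct rac-(3aR,7S,7aS)-3a,7-dimethyl-3a,4,7,7a-tetrahydro-2-benzofuran-1,3-dione F6. Allylic hydroxylation of the tertiary allylic C–H with SeO2/t-BuOOH (ene reaction, then [2,3]-shift, with retention) gives the 7-hydroxy anhydride F7. Hydrogenation (H2, Pd/C) gives the saturated hydroxy anhydride F8, which is opened with lithium (−)-mentholate as in step 4 and comes back to the route at 7.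

Step 8 (Morita–Baylis–Hillman reaction) may fail because the amine can add to propynal or the vinyl ketone can dimerise. The fallback is a chalcogenide Michael–aldol sequence. It sets out from 12 and 13: Me2AlSePh adds to the vinyl ketone and the aluminium enolate is trapped by the ynal to give 3-hydroxy-4-[(phenylselanyl)methyl]non-8-en-1-yn-5-one F9. Oxidation with H2O2 and selenoxide syn-elimination comes back to the route at 14.

**Further compounds**
F1 | step 10 | 4-[(1R,3aR,7R,7aS)-7-hydroxy-3a,7-dimethyl-3-oxooctahydro-2-benzofuran-1-yl]butan-2-one | CC(=O)CC[C@H]1OC(=O)[C@]2(C)CCC[C@@](C)(O)[C@H]12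
F2 | step 10 | 4-[(1R,3aR,7R,7aS)-7-hydroxy-3a,7-dimethyl-3-oxooctahydro-2-benzofuran-1-yl]-3-methylidenebutan-2-one | CC(=O)C(=C)C[C@H]1OC(=O)[C@]2(C)CCC[C@@](C)(O)[C@H]12
F3 | step 10 | 2-[(1R)-5-{[(1R,3aR,7R,7aS)-7-hydroxy-3a,7-dimethyl-3-oxooctahydro-2-benzofuran-1-yl]methyl}-4-oxocyclohex-2-en-1-yl]acetaldehyde (epimers at ring C5) | O=CC[C@@H]1C=CC(=O)C(C[C@H]2OC(=O)[C@]3(C)CCC[C@@](C)(O)[C@H]23)C1
F4 | step 10 | 2-[(1S)-5-{[(1R,3aR,7R,7aS)-7-hydroxy-3a,7-dimethyl-3-oxooctahydro-2-benzofuran-1-yl]methyl}-4-oxocyclohex-2-en-1-yl]prop-2-enal (epimers at ring C5) | O=CC(=C)[C@@H]1C=CC(=O)C(C[C@H]2OC(=O)[C@]3(C)CCC[C@@](C)(O)[C@H]23)C1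
F5 | step 10 | (1R,5S,7R)-7-hydroxy-1-{[(1R,3aR,7R,7aS)-7-hydroxy-3a,7-dimethyl-3-oxooctahydro-2-benzofuran-1-yl]methyl}-6-methylidenebicyclo[3.2.1]oct-3-en-2-one | C=C1[C@@H]2C=CC(=O)[C@@](C[C@H]3OC(=O)[C@]4(C)CCC[C@@](C)(O)[C@H]34)(C2)[C@@H]1O
F6 | step 2 | rac-(3aR,7S,7aS)-3a,7-dimethyl-3a,4,7,7a-tetrahydro-2-benzofuran-1,3-dione | O=C1OC(=O)[C@]2(C)CC=C[C@H](C)[C@H]12
F7 | step 2 | rac-(3aR,7R,7aR)-7-hydroxy-3a,7-dimethyl-3a,4,7,7a-tetrahydro-2-benzofuran-1,3-dione | O=C1OC(=O)[C@]2(C)CC=C[C@@](C)(O)[C@H]12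
F8 | step 2 | rac-(3aR,7R,7aR)-7-hydroxy-3a,7-dimethylhexahydro-2-benzofuran-1,3-dione | O=C1OC(=O)[C@]2(C)CCC[C@@](C)(O)[C@H]12
F9 | step 8 | 3-hydroxy-4-[(phenylselanyl)methyl]non-8-en-1-yn-5-one (diastereomers, racemic) | C#CC(O)C(C[Se]c1ccccc1)C(=O)CCC=C
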